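It is impossible for one percent of Z to be counted twice, so reckon the new flasks from a balance: what a finished flask holds besides E went elsewhere.

| flask | Z | J | D | L | temperature | remark | time |
|---|---|---|---|---|---|---|---|
| spring | 0.18 M | 2 equiv | 1.1 equiv | 0.027 M | 60 °C | run made earlier |  |
| midnight | 0.18 M | 2 equiv | 1.1 equiv | 0.11 M | 88 °C | run made earlier |  |
| noon | 0.090 M | 2 equiv | 1.1 equiv | 0.054 M | 60 °C | run made earlier |  |
| Saturday's | 0.18 M | 2.00 equiv | 1.10 equiv | 0.0540 M | 65 °C |  | 3.0 h |
| Sunday's | 0.18 M | 2.00 equiv | 1.10 equiv | 0.0540 M | 95 °C |  | 3.0 h |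
| Friday's | 0.18 M | 2.00 equiv | 1.10 equiv | 0.0540 M | 110 °C |  | 3.0 h |
| Monday's | 0.18 M | 2.00 equiv | 1.10 equiv | 0.0540 M | 80 °C |  | 3.0 h |

spring run (percent of the Z charged)

| time / h | E / % | Z / % |
|---|---|---|
| 0.667 | 77 | 8 |
| 1.33 | 86 | 2 |
| 2.00 | 91 | 1 |
| 2.50 | 93 | 1 |

midnight run (percent of the Z charged)

| time / min | E / % | Z / % |
|---|---|---|
| 6.00 | 69 | 9 |
| 15.0 | 79 | 3 |
| 30.0 | 84 | 0 |
| 50.0 | 83 | 2 |

noon run (percent of the Z charged)

| time / h | E / % | Z / % |
|---|---|---|
| 0.333 | 49 | 16 |
| 0.833 | 63 | 8 |
| 1.50 | 74 | 2 |
| 2.50 | 78 | 1 |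

(scatter of a reading: 1.5 percentage points)

1. the flask with the highest amount of E, in percent of the Z charged ("all alike" if they lie within 1.5 percentage points) (Saturday's / Sunday's / Friday's / Monday's / all alike)
2. final E, as a percentage of the Z charged, in Saturday's
3. final E, as a percentage of the Z charged, in Sunday's
4. final E, as a percentage of the Z charged, in Friday's
5. final E, as a percentage of the Z charged, in Monday's

Time needs little care: the spring run read Z at 1 % by 2.50 h, and Saturday's, the coolest new flask, is hotter than the spring run and runs longer. The loss reads 6.00 % in the spring run, with 0.150 of L per Z charged, and 21.0 % in the noon run, with 0.600, so assume one unseen active form of Z which D turns into E and L into a side product, each consumed one for one. Then the rate to E over the rate to the side product equals a constant times D over L, and as that ratio drifts, the logarithm of the fraction of D left over the logarithm of the fraction of L left stays equal to the constant: call it the selectivity factor.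

This is the number to know well. The spring run reads 3.66 and the midnight run 4.75. Starting from the mean of those two runs' E, 88.5 %, one pass through the balance at the new recipe gives 89.2 % and 91.3 %, so the gap matters. But one standard deviation on the spring E lifts its reading to 5.49, past midnight's, so I read no temperature trend from these two runs. Take their mean, 4.20. Two passes give 90.3 %, then 89.9 %, in each new flask, which I call alike.

The forecast named Friday's, with E at 89 %, 90.5 %, 92 % and 92.5 % from coolest to hottest, holding that “Heat therefore favours E modestly”.

The flasks give all alike: Saturday's 89.5 %, Monday's 89.5 %, Sunday's 89.3 %, Friday's 89.2 %.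

    X + L → Q (k = 0.0110 M⁻¹ s⁻¹, Ea = 68.0 kJ mol⁻¹)
    Z + J ⇌ G + X, settled at all times (K = 1.00, ΔH = −20.0 kJ mol⁻¹)
    D + X → E (k = 0.0430 M⁻¹ s⁻¹, Ea = 66.0 kJ mol⁻¹)
    (constants at 80 °C)

In Saturday's, X goes to E 15 times as fast as to Q just after the start, where the carried factor with the charges gives 15.4, and that ratio has drifted to 4.2 at 3.00 h. Across the four flasks E spans 0.30 percentage points, under the margin of 1.5 points.

In the neighbour of Saturday's, with Z at 0.045 M, L stands at 1.20 equiv, so the factor gives a starting ratio of rate to E over rate to Q of 3.85, and passes from that share swing through 68.5 %, 75.2 % and 71.3 %. That neighbour holds E 70.4 % and Q 26.9 % at 3.00 h, with Z 1.11 % and X 1.54 % still there.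

The readings stem from a simulated flask from invented constants.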